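## The problem

Target 25 is a trimer of 8-methoxynaphthalen-1-ol (C33H26O6). The central unit B carries unit A at B2 and unit C at B4; unit A is joined through its C2 (ortho to its hydroxyl) and unit C through its C1 (para to its hydroxyl). Both biaryl bonds are awkward for cross-coupling: A2–B2 lies between two oxygenated carbons, and B4–C1 is of 1,1'-binaphthyl type with a peri hydrogen on each side. A coupling approach would also need three differently functionalised copies of one monomer, each halogenated or metalated at the correct one of two competing positions (C2 or C4).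

There is no stereocentre. The two axes are not expected to be configurationally stable at ambient temperature, so any sp3 centre made on the way only has to be erased again.

Three free hydroxyls sit beside three methyl ethers. The hydroxyls must therefore travel under a group that comes off without Lewis-acid demethylation conditions, and the electron-rich naphthols, which oxidise and couple easily, should be unmasked last.

The feature that opens the structure is the phenol ring of unit B. B1 (C–OH) hangs on B8a, whose neighbour B8 bears OMe; B2 carries an aryl group, B3 a hydrogen, and B4 an aryl group. Read as B8a–B1(O)–B2(Ar)–B3–B4(Ar)–B4a, this is an aryl ketone carbon, the two carbons of a 1-arylvinyl unit and an aryl-bearing benzylic carbon. That is the atom pattern produced when a 1-arylvinyl anion adds to an 8-arylbenzocyclobutenone with OMe beside the carbonyl-bearing ring carbon and the four-membered ring expands.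

## Retrosynthesis

**25 back to 23.** No skeletal bond is cut. The two methoxymethyl (MOM) ethers of 24 are removed last with aqueous acid, which leaves the methyl ethers alone. The central naphthol of 24 is traced to the 2,4-diaryl-8-methoxy-1-tetralone 23, two hydrogens richer. The forward step needs an oxidant that removes H from C2/C3 of 23 and stops at the naphthol; it also erases both sp3 centres, so their configuration never matters.

**23 back to 12 and 19 (key cut).** B1–B2 and B3–B4 are cut. Cutting instead at A2–B2 or B4–C1 would bring back the hindered couplings and the C2/C4 selectivity problem. Here both biaryl bonds are already present as ordinary aryl–C(sp2) and aryl–C(sp3) bonds in two small pieces, each holding one naphthalene: benzocyclobutenone 12 and vinyllithium 19. The forward reaction needs carbonyl addition to win over deprotonation of 12, the alkoxide 20 to open with oxygen outward, and the ring-opened anion 21 to close to enolate 22.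

**19 back to 2.** The vinyllithium comes from trisylhydrazone 18 by Shapiro reaction, and 18 from methyl ketone 16 and hydrazide 17. The A2–acetyl bond is cut by directed ortho-metalation of MOM ether 13 (via aryllithium 15) and acylation with amide 14; 13 is the MOM ether of 2. A Fries route to 16 was ranked second because it needs a Lewis acid next to the peri methyl ether. Metalation uses the MOM group both as director and as the final protecting group.

**12 back to 7 and 9.** The two bonds from the benzo ring to the four-membered ring (B8a–B1 and B4a–B4) are cut: ketone 12 comes from silyl ketal 11, the [2+2] adduct of 3-methoxybenzyne 10 with ketene silyl acetal 7. The polarisation of 10 places the ketal carbon beside the OMe-bearing carbon, which fixes the peri OMe/OH relation of unit B. The aryne is released from bromo triflate 9 (from phenol 8) by halogen–lithium exchange. A fluoride-triggered aryne precursor was set aside because fluoride would also attack the silyl group of 7.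

**7 back to 1.** The ketene acetal is the enol silyl ether of arylacetate 6. The C1(unit C)–CH2 bond is cut to bromide 4 and Reformatsky reagent 5, a neutral palladium-catalysed coupling that tolerates the MOM ether. Bromide 4 is the MOM ether of 3, the para-bromination product of 2, and 2 is the monomethyl ether of diol 1. Both naphthalene-bearing branches thus diverge from 2.

## Roads not taken

**Alternative 1:** The A2–B2 bond is cut last. A 2-brominated unit A and a preformed B–C binaphthol would be tied through their hydroxyls as the diisopropylsilylene diether A2. Pd(OAc)2, a trialkylphosphine, Cs2CO3 and pivalic acid would then arylate B2–H intramolecularly, closing the seven-membered dioxasilepine A1; fluoride would free both hydroxyls.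
- Merits: three intact naphthalenes, no redox adjustment, and a tether that enforces the ortho,ortho' regiochemistry.
- Weak points: an unsymmetrical diaryloxysilane of two hindered, hydrogen-bonded naphthols is hard to make cleanly, and aryl Si–O bonds are unlikely to survive carbonate and pivalate at C–H arylation temperatures. The B4–C1 bond still needs a separate hindered cross-coupling, with selective C2 and C4 halogenations. This tethered arylation also has no close precedent.
- Comparison: this road is better in avoiding the oxidation of step 13. The chosen plan offers in return a key step with class precedent and no bond formation at a hindered aromatic carbon.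

**Alternative 2:** The phenol ring of unit A is cut at A1–A8a. The 2,4-diarylbut-3-enoic acid A4, heated with acetic anhydride and sodium acetate, would give a dienylketene whose six-electron electrocyclisation closes ring A as naphthyl acetate A3.
- Merits: the ring closure is thermal, classical and free of organometallics, and in that respect more dependable than step 12.
- Weak points: closure must occur ortho to OMe, so a bromine blocker is carried and later removed. A4 is a β,γ-unsaturated α-aryl acid that can slip into conjugation. The B–C unit bearing an acetic acid chain at B2 must be built first, so the hindered B4–C1 coupling and the C2/C4 differentiation of unit B remain.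
- Comparison: the chosen plan is shorter and creates both aryl attachments of the hub in the ring-forming event, with no blocking halogen.

**Alternative 3:** Unit A is cut at A1–A2 and A2–A3. The benzylic Grignard reagent A7 (B–C dimer with CH2MgBr at B2) would add to the lactone carbonyl of 8-methoxyisocoumarin A6; ring opening and intramolecular aldol condensation would give A5 with a free A1 hydroxyl.
- Merits: redox-neutral, the new ring arrives aromatic, the peri OMe/OH relation of unit A is written into A6, and the three hydroxyls come out differentiated. In oxidation-state economy this road is better than the chosen one.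
- Weak points: electron-rich naphthylmethyl Grignard reagents homocouple on formation and can react through the ring carbon, and the lactone can take up two equivalents. A7 presupposes the B–C biaryl plus a three-step homologation at B2, and A6 needs several steps of its own.
- Comparison: the chosen plan offers a shorter longest sequence and a hub assembled from two monoaryl pieces that each descend from 2.

Key step: step 12

Remark on the chemistry: 25 has no stereocentre, and its axes (A2–B2 with two ortho substituents, B4–C1 of 1,1'-binaphthyl type) are assumed to rotate at ambient temperature, so no axial configuration is set. Compounds 11, 12, 20, 22 and 23 are racemic; 11 and 23 are diastereomer mixtures.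

Remark on materials: 1, 5 (as its THF solution), 8, 14 and 17 are taken as purchased.

## Route

Step 1
Reactants: 1 naphthalene-1,8-diol
Product: 2 8-methoxynaphthalen-1-ol
Conditions: MeI (1.05 equiv), K2CO3, acetone, reflux
Reagents that add atoms: iodomethane, CI
Why: Williamson etherification; the monoanion is held by the peri hydrogen bond and the remaining OH of 2 is much less acidic, so methylation should stop after one oxygen.

Step 2
Reactants: 2 8-methoxynaphthalen-1-ol
Product: 3 4-bromo-8-methoxynaphthalen-1-ol
Conditions: NBS (1.0 equiv), MeCN, −30 to 0 °C, dark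
Reagents that add atoms: N-bromosuccinimide, O=C1CCC(=O)N1Br
Why: Electrophilic aromatic bromination; the phenol ring is more activated than the anisole ring, and the alpha position para to OH (C4) is the usual site for 1-naphthols with NBS in a polar solvent at low temperature.

Step 3
Reactants: 3 4-bromo-8-methoxynaphthalen-1-ol
Product: 4 1-bromo-5-methoxy-4-(methoxymethoxy)naphthalene
Conditions: NaH, DMF, 0 °C; MOMCl, 0 °C to rt
Reagents that add atoms: chloromethyl methyl ether, COCCl
Why: O-alkylation of the sodium naphtholate; full deprotonation overcomes the peri hydrogen bond that makes this OH sluggish with amine bases.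

Step 4
Reactants: 4 1-bromo-5-methoxy-4-(methoxymethoxy)naphthalene; 5 (2-ethoxy-2-oxoethyl)zinc bromide
Product: 6 ethyl 2-[5-methoxy-4-(methoxymethoxy)naphthalen-1-yl]acetate
Conditions: Pd2(dba)3 (2.5 mol %), XPhos (10 mol %), THF, 65 °C
Reagents that add atoms: none
Why: Negishi-type cross-coupling of a Reformatsky reagent with an aryl bromide (ester α-arylation under neutral conditions); the MOM acetal and methyl ether are inert to the zinc enolate, and diarylation is not expected because the product is not re-enolised.

Step 5
Reactants: 6 ethyl 2-[5-methoxy-4-(methoxymethoxy)naphthalen-1-yl]acetate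
Product: 7 tert-butyl({1-ethoxy-2-[5-methoxy-4-(methoxymethoxy)naphthalen-1-yl]ethenyl}oxy)dimethylsilane (E/Z mixture)
Conditions: LiN(i-Pr)2, THF, −78 °C; TBSCl, DMPU, −78 °C to rt; pentane, filtration, used crude
Reagents that add atoms: tert-butyldimethylsilyl chloride, CC(C)(C)[Si](C)(C)Cl
Why: Kinetic enolisation of an arylacetate and O-silylation in the presence of DMPU gives the ketene silyl acetal; the alkene geometry is irrelevant because both alkene carbons become ring atoms of 11.

Step 6
Reactants: 8 2-bromo-3-methoxyphenol
Product: 9 2-bromo-3-methoxyphenyl trifluoromethanesulfonate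
Conditions: Tf2O, pyridine, CH2Cl2, 0 °C
Reagents that add atoms: trifluoromethanesulfonic anhydride, O=S(=O)(OS(=O)(=O)C(F)(F)F)C(F)(F)F
Why: Routine O-triflation of a phenol; the ortho bromine and the triflate together form the aryne precursor.

Step 7
Reactants: 9 2-bromo-3-methoxyphenyl trifluoromethanesulfonate; 7 tert-butyl({1-ethoxy-2-[5-methoxy-4-(methoxymethoxy)naphthalen-1-yl]ethenyl}oxy)dimethylsilane
Product: 11 tert-butyl({7-ethoxy-5-methoxy-8-[5-methoxy-4-(methoxymethoxy)naphthalen-1-yl]bicyclo[4.2.0]octa-1,3,5-trien-7-yl}oxy)dimethylsilane (racemic diastereomer mixture), via 3-methoxybenzyne 10 (not isolated)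
Conditions: 7 (1.0 equiv), 9 (1.5 equiv), n-BuLi (1.5 equiv, slow addition), THF, −78 °C
Reagents that add atoms: none
Why: Bromine–lithium exchange and loss of lithium triflate release aryne 10, and the nucleophilic carbon of 7 attacks the aryne carbon meta to OMe so that the aryl anion forms ortho to OMe and closes on the oxocarbenium carbon; this known aryne–ketene silyl acetal [2+2] cycloaddition places the ketal carbon beside the OMe-bearing carbon.

Step 8
Reactants: 11 tert-butyl({7-ethoxy-5-methoxy-8-[5-methoxy-4-(methoxymethoxy)naphthalen-1-yl]bicyclo[4.2.0]octa-1,3,5-trien-7-yl}oxy)dimethylsilane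
Product: 12 5-methoxy-8-[5-methoxy-4-(methoxymethoxy)naphthalen-1-yl]bicyclo[4.2.0]octa-1,3,5-trien-7-one (racemic)
Conditions: 46% aq. HF, MeCN, 0 °C; NaHCO3 work-up
Reagents that add atoms: none
Why: Fluoride removes the silyl group of the mixed ketal and the hemiketal collapses to the ketone with loss of ethanol; the aryl MOM ether should tolerate brief exposure to dilute HF at 0 °C, and acidic conditions avoid the alkoxide that would open the four-membered ring.

Step 9
Reactants: 2 8-methoxynaphthalen-1-ol
Product: 13 1-methoxy-8-(methoxymethoxy)naphthalene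
Conditions: NaH, DMF, 0 °C; MOMCl, 0 °C to rt
Reagents that add atoms: chloromethyl methyl ether, COCCl
Why: O-alkylation of the sodium naphtholate, as in step 3; the MOM group installed here is both the metalation director for step 10 and the final protecting group of unit A.

Step 10
Reactants: 13 1-methoxy-8-(methoxymethoxy)naphthalene; 14 N-methoxy-N-methylacetamide
Product: 16 1-[8-methoxy-1-(methoxymethoxy)naphthalen-2-yl]ethan-1-one, via aryllithium 15 (not isolated)
Conditions: n-BuLi, TMEDA, Et2O, 0 °C to rt; then 14, −78 to 0 °C; aq. work-up
Reagents that add atoms: none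
Why: Directed ortho-metalation; the MOM acetal is a stronger director than OMe and the peri position is blocked, so lithiation should occur at C2, and the N-methoxy-N-methyl amide stops at the ketone through its chelated tetrahedral adduct.

Step 11
Reactants: 16 1-[8-methoxy-1-(methoxymethoxy)naphthalen-2-yl]ethan-1-one; 17 2,4,6-triisopropylbenzenesulfonyl hydrazide
Product: 18 N'-{1-[8-methoxy-1-(methoxymethoxy)naphthalen-2-yl]ethylidene}-2,4,6-tri(propan-2-yl)benzenesulfonohydrazide
Conditions: THF, cat. AcOH, 4 Å MS, rt
Reagents that add atoms: none
Why: Condensation of a methyl ketone with an arenesulfonyl hydrazide; the mild acid catalyst leaves the MOM ether intact, and the triisopropyl groups later block ortho-lithiation of the sulfonyl ring.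

Step 12
Reactants: 18 N'-{1-[8-methoxy-1-(methoxymethoxy)naphthalen-2-yl]ethylidene}-2,4,6-tri(propan-2-yl)benzenesulfonohydrazide; 12 5-methoxy-8-[5-methoxy-4-(methoxymethoxy)naphthalen-1-yl]bicyclo[4.2.0]octa-1,3,5-trien-7-one
Product: 23 8-methoxy-2-[8-methoxy-1-(methoxymethoxy)naphthalen-2-yl]-4-[5-methoxy-4-(methoxymethoxy)naphthalen-1-yl]-3,4-dihydronaphthalen-1(2H)-one (racemic cis/trans mixture), via vinyllithium 19 (not isolated), via lithium benzocyclobutenoxide 20 (not isolated), via ortho-quinodimethane enolate 21 (not isolated), via lithium tetralone enolate 22 (not isolated)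
Conditions: 18 (1.3 equiv), n-BuLi (2.0 equiv per 18), THF, −78 to 0 °C until N2 evolution ends; recool to −78 °C, add 12 (1.0 equiv) in THF; −78 °C to rt; aq. work-up
Reagents that add atoms: none
Why: Shapiro reaction (double deprotonation of 18 at N–H and CH3, loss of sulfinate and N2) gives vinyllithium 19, which adds to the strained carbonyl of 12 anti to the C8 aryl group, helped by chelation to the neighbouring OMe, to give alkoxide 20 and so form B1–B2. The oxyanion then drives a conrotatory four-electron opening of the C7–C8 bond below room temperature, with oxygen turning outward and the vinyl group inward, to give 21, which is equally a delocalised benzylic anion conjugated to an aryl vinyl ketone. A disrotatory six-electron closure between the vinyl CH2 and the aryl-bearing methine (in polar terms a 6-endo conjugate addition) forms B3–B4, closes the six-membered ring, restores the benzene ring and gives enolate 22, protonated on work-up to 23. The closest known reaction type is the oxyanion-accelerated ring opening of 1-alkenylbenzocyclobutenols followed by six-electron electrocyclisation to tetralones. The aryl group at C8, cis to oxygen after anti addition, turns inward on opening; this slows the closure but should not block it, because the exocyclic bond of the delocalised anion can rotate. The new centre at C4 is set in the ring closure and that at C2 by protonation of 22; neither is controlled and both are removed in step 13. The step needs addition to outrun deprotonation of the doubly benzylic C8–H, which the antiaromatic character of the benzocyclobutenone enolate and the low temperature should secure. No regiochemical choice remains, since only one carbonyl, one breakable ring bond and one vinyl terminus are present.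

Step 13
Reactants: 23 8-methoxy-2-[8-methoxy-1-(methoxymethoxy)naphthalen-2-yl]-4-[5-methoxy-4-(methoxymethoxy)naphthalen-1-yl]-3,4-dihydronaphthalen-1(2H)-one
Product: 24 8-methoxy-2-[8-methoxy-1-(methoxymethoxy)naphthalen-2-yl]-4-[5-methoxy-4-(methoxymethoxy)naphthalen-1-yl]naphthalen-1-ol
Conditions: DDQ (1.1 equiv), 1,4-dioxane, 60–80 °C
Reagents that add atoms: none
Why: Quinone dehydrogenation of a readily enolised 2-aryl-1-tetralone; hydride loss from C3 of the enol or from the doubly benzylic C4 gives a naphthalenone that tautomerises to the 1-naphthol, both diastereomers converge, and MOM and methyl ethers are inert to DDQ.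

Step 14
Reactants: 24 8-methoxy-2-[8-methoxy-1-(methoxymethoxy)naphthalen-2-yl]-4-[5-methoxy-4-(methoxymethoxy)naphthalen-1-yl]naphthalen-1-ol
Product: 25 2-(1-hydroxy-8-methoxynaphthalen-2-yl)-4-(4-hydroxy-5-methoxynaphthalen-1-yl)-8-methoxynaphthalen-1-ol (CNP0542019.0)
Conditions: 3 M HCl, MeOH/THF, 45 °C, argon
Reagents that add atoms: none
Why: Acid-catalysed acetal exchange removes both MOM groups as dimethoxymethane while the aryl methyl ethers stay untouched; exclusion of air protects the electron-rich trinaphthol.

## Compound list

1 | naphthalene-1,8-diol | Oc1cccc2cccc(O)c12 | starting material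
2 | 8-methoxynaphthalen-1-ol | COc1cccc2cccc(O)c12 | intermediate
3 | 4-bromo-8-methoxynaphthalen-1-ol | COc1cccc2c(Br)ccc(O)c12 | intermediate
4 | 1-bromo-5-methoxy-4-(methoxymethoxy)naphthalene | COCOc1ccc(Br)c2cccc(OC)c12 | intermediate
5 | (2-ethoxy-2-oxoethyl)zinc bromide | CCOC(=O)C[Zn]Br | starting material
6 | ethyl 2-[5-methoxy-4-(methoxymethoxy)naphthalen-1-yl]acetate | CCOC(=O)Cc1ccc(OCOC)c2c(OC)cccc12 | intermediate
7 | tert-butyl({1-ethoxy-2-[5-methoxy-4-(methoxymethoxy)naphthalen-1-yl]ethenyl}oxy)dimethylsilane, E/Z mixture | CCOC(O[Si](C)(C)C(C)(C)C)=Cc1ccc(OCOC)c2c(OC)cccc12 | intermediate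
8 | 2-bromo-3-methoxyphenol | COc1cccc(O)c1Br | starting material
9 | 2-bromo-3-methoxyphenyl trifluoromethanesulfonate | COc1cccc(OS(=O)(=O)C(F)(F)F)c1Br | intermediate
10 | 3-methoxybenzyne (1-methoxy-2,3-didehydrobenzene) | COC1=CC=CC#C1 | intermediate
11 | tert-butyl({7-ethoxy-5-methoxy-8-[5-methoxy-4-(methoxymethoxy)naphthalen-1-yl]bicyclo[4.2.0]octa-1,3,5-trien-7-yl}oxy)dimethylsilane, racemic, diastereomer mixture | CCOC1(O[Si](C)(C)C(C)(C)C)C(c2ccc(OCOC)c3c(OC)cccc23)c2cccc(OC)c21 | intermediate
12 | 5-methoxy-8-[5-methoxy-4-(methoxymethoxy)naphthalen-1-yl]bicyclo[4.2.0]octa-1,3,5-trien-7-one, racemic | COc1cccc2c1C(=O)C2c1ccc(OCOC)c2c(OC)cccc12 | intermediate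
13 | 1-methoxy-8-(methoxymethoxy)naphthalene | COCOc1cccc2cccc(OC)c12 | intermediate
14 | N-methoxy-N-methylacetamide | CON(C)C(C)=O | starting material
15 | [8-methoxy-1-(methoxymethoxy)naphthalen-2-yl]lithium | [Li]c1ccc2cccc(OC)c2c1OCOC | intermediate
16 | 1-[8-methoxy-1-(methoxymethoxy)naphthalen-2-yl]ethan-1-one | CC(=O)c1ccc2cccc(OC)c2c1OCOC | intermediate
17 | 2,4,6-triisopropylbenzenesulfonyl hydrazide | CC(C)c1cc(C(C)C)c(S(=O)(=O)NN)c(C(C)C)c1 | starting material
18 | N'-{1-[8-methoxy-1-(methoxymethoxy)naphthalen-2-yl]ethylidene}-2,4,6-tri(propan-2-yl)benzenesulfonohydrazide, C=N geometry not assigned | CC(=NNS(=O)(=O)c1c(C(C)C)cc(C(C)C)cc1C(C)C)c1ccc2cccc(OC)c2c1OCOC | intermediate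
19 | {1-[8-methoxy-1-(methoxymethoxy)naphthalen-2-yl]ethenyl}lithium | [Li]C(=C)c1ccc2cccc(OC)c2c1OCOC | intermediate
20 | lithium 7-{1-[8-methoxy-1-(methoxymethoxy)naphthalen-2-yl]ethenyl}-5-methoxy-8-[5-methoxy-4-(methoxymethoxy)naphthalen-1-yl]bicyclo[4.2.0]octa-1,3,5-trien-7-olate, racemic | [Li]OC1(C(=C)c2ccc3cccc(OC)c3c2OCOC)C(c2ccc(OCOC)c3c(OC)cccc23)c2cccc(OC)c21 | intermediate
21 | ring-opened lithium dienolate (ortho-quinodimethane: exocyclic C(OLi)(1-arylvinyl)= and =CH(aryl) on a 3-methoxycyclohexa-2,4-diene-1,6-diylidene), exocyclic geometry not fixed | [Li]OC(C(=C)c1ccc2cccc(OC)c2c1OCOC)=C1C(OC)=CC=CC1=Cc1ccc(OCOC)c2c(OC)cccc12 | intermediate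
22 | lithium enolate of 23 (lithium 8-methoxy-2-aryl-4-aryl-3,4-dihydronaphthalen-1-olate), racemic | [Li]OC1=C(c2ccc3cccc(OC)c3c2OCOC)CC(c2ccc(OCOC)c3c(OC)cccc23)c2cccc(OC)c21 | intermediate
23 | 8-methoxy-2-[8-methoxy-1-(methoxymethoxy)naphthalen-2-yl]-4-[5-methoxy-4-(methoxymethoxy)naphthalen-1-yl]-3,4-dihydronaphthalen-1(2H)-one, racemic, cis/trans mixture | COc1cccc2c1C(=O)C(c1ccc3cccc(OC)c3c1OCOC)CC2c1ccc(OCOC)c2c(OC)cccc12 | intermediate
24 | 8-methoxy-2-[8-methoxy-1-(methoxymethoxy)naphthalen-2-yl]-4-[5-methoxy-4-(methoxymethoxy)naphthalen-1-yl]naphthalen-1-ol | COc1cccc2c(-c3ccc(OCOC)c4c(OC)cccc34)cc(-c3ccc4cccc(OC)c4c3OCOC)c(O)c12 | intermediate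
25 | 2-(1-hydroxy-8-methoxynaphthalen-2-yl)-4-(4-hydroxy-5-methoxynaphthalen-1-yl)-8-methoxynaphthalen-1-ol (CNP0542019.0), no stereocentre | COc1cccc2ccc(-c3cc(-c4ccc(O)c5c(OC)cccc45)c4cccc(OC)c4c3O)c(O)c12 | target

## Step count and risks

Total: 14 steps. Longest linear sequence: 10 steps (1, 2, 3, 4, 5, 7, 8, 12, 13, 14). The unit A branch (steps 9–11) and the aryne precursor (step 6) are side branches.

**Step 12 (key step).** The most likely failure is proton abstraction from the doubly benzylic C8–H of 12 by 19 in place of carbonyl addition. The second is protonation of the ring-opened benzylic anion before it closes, because the inward-turned aryl group slows the closure. The fallback separates addition from ring expansion and sets out from 12 and 19.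
- The vinyllithium is transmetalated with anhydrous CeCl3 and added at −78 °C. A cold quench should give the carbinol 7-{1-[8-methoxy-1-(methoxymethoxy)naphthalen-2-yl]ethenyl}-5-methoxy-8-[5-methoxy-4-(methoxymethoxy)naphthalen-1-yl]bicyclo[4.2.0]octa-1,3,5-trien-7-ol F1.
- Heating F1 in toluene opens the ring thermally under neutral conditions. This should give 23 directly or, by 1,5-hydrogen shift in the hydroxy-ortho-quinodimethane, the ketone 1-(2-methoxy-6-{[5-methoxy-4-(methoxymethoxy)naphthalen-1-yl]methyl}phenyl)-2-[8-methoxy-1-(methoxymethoxy)naphthalen-2-yl]prop-2-en-1-one F2.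
- F2 is closed with KOt-Bu in THF by 6-endo conjugate addition of its dienolate. The route is rejoined at 23.

**Step 7.** The zwitterion formed after the first C–C bond may fail to close because of the naphthyl group on the attacking carbon, so that silyl transfer gives an open-chain α-arylated ester. n-BuLi may also consume the aryne. The fallback replaces the ketene acetal by an aldehyde enolate and sets out from 6.
- i-Bu2AlH at −78 °C should give 2-[5-methoxy-4-(methoxymethoxy)naphthalen-1-yl]acetaldehyde F3.
- The lithium enolate of F3 (lithium 2,2,6,6-tetramethylpiperidide, THF, −78 °C) is combined with 3-methoxybenzyne made in the same flask from 3-bromoanisole and the same base. The aryne–enolate [2+2] reaction, with the same regiochemical bias, should give 5-methoxy-8-[5-methoxy-4-(methoxymethoxy)naphthalen-1-yl]bicyclo[4.2.0]octa-1,3,5-trien-7-ol F4.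
- Dess–Martin periodinane oxidises F4, and the route is rejoined at 12.

**Step 13.** The freshly formed electron-rich naphthol may be over-oxidised by DDQ (phenoxyl radical coupling or quinone-type products), or hydride abstraction may be too slow at temperatures the substrate tolerates. The fallback is a Saegusa–Ito sequence from 23.
- KN(SiMe3)2 and Me3SiCl should give the enol ether ({8-methoxy-2-[8-methoxy-1-(methoxymethoxy)naphthalen-2-yl]-4-[5-methoxy-4-(methoxymethoxy)naphthalen-1-yl]-3,4-dihydronaphthalen-1-yl}oxy)trimethylsilane F5.
- Stoichiometric Pd(OAc)2 in MeCN dehydrosilylates F5 through an oxa-π-allyl complex of divalent palladium and β-hydride loss from C3. The resulting naphthalenone tautomerises, and the route is rejoined at 24.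

**Step 2.** Site selectivity may be poor (attack at C2, or at C5 of the methoxy ring), and overbromination may follow. The fallback deactivates one ring with a sulfonate that cannot migrate between the peri oxygens, and sets out from 1.
- TsCl and Et3N should give 8-hydroxynaphthalen-1-yl 4-methylbenzenesulfonate F6.
- NBS brominates only the free phenol ring, para to OH, to give 5-bromo-8-hydroxynaphthalen-1-yl 4-methylbenzenesulfonate F7.
- NaH and MOMCl give 5-bromo-8-(methoxymethoxy)naphthalen-1-yl 4-methylbenzenesulfonate F8.
- KOH in MeOH/THF removes the sulfonate to give 5-bromo-8-(methoxymethoxy)naphthalen-1-ol F9.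
- MeI and K2CO3 methylate F9, and the route is rejoined at 4.

**Step 10.** Metalation may be incompletely regioselective (C7 beside OMe competing with C2), and proton transfer from amide 14 to aryllithium 15 would return 13. The fallback brings in the acetyl group by rearrangement and sets out from 2.
- Acetyl chloride and pyridine should give 8-methoxynaphthalen-1-yl acetate F10.
- Ortho-Fries rearrangement with BF3·OEt2 at about 80 °C should give the chelated ketone 1-(1-hydroxy-8-methoxynaphthalen-2-yl)ethan-1-one F11.
- NaH and MOMCl protect F11, and the route is rejoined at 16.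

## Further compounds

F1 | step 12 | 7-{1-[8-methoxy-1-(methoxymethoxy)naphthalen-2-yl]ethenyl}-5-methoxy-8-[5-methoxy-4-(methoxymethoxy)naphthalen-1-yl]bicyclo[4.2.0]octa-1,3,5-trien-7-ol, racemic, relative configuration not assigned | OC1(C(=C)c2ccc3cccc(OC)c3c2OCOC)C(c2ccc(OCOC)c3c(OC)cccc23)c2cccc(OC)c21
F2 | step 12 | 1-(2-methoxy-6-{[5-methoxy-4-(methoxymethoxy)naphthalen-1-yl]methyl}phenyl)-2-[8-methoxy-1-(methoxymethoxy)naphthalen-2-yl]prop-2-en-1-one | C=C(C(=O)c1c(OC)cccc1Cc1ccc(OCOC)c2c(OC)cccc12)c1ccc2cccc(OC)c2c1OCOC
F3 | step 7 | 2-[5-methoxy-4-(methoxymethoxy)naphthalen-1-yl]acetaldehyde | O=CCc1ccc(OCOC)c2c(OC)cccc12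
F4 | step 7 | 5-methoxy-8-[5-methoxy-4-(methoxymethoxy)naphthalen-1-yl]bicyclo[4.2.0]octa-1,3,5-trien-7-ol, racemic, diastereomer mixture | OC1C(c2ccc(OCOC)c3c(OC)cccc23)c2cccc(OC)c21
F5 | step 13 | ({8-methoxy-2-[8-methoxy-1-(methoxymethoxy)naphthalen-2-yl]-4-[5-methoxy-4-(methoxymethoxy)naphthalen-1-yl]-3,4-dihydronaphthalen-1-yl}oxy)trimethylsilane, racemic | C[Si](C)(C)OC1=C(c2ccc3cccc(OC)c3c2OCOC)CC(c2ccc(OCOC)c3c(OC)cccc23)c2cccc(OC)c21
F6 | step 2 | 8-hydroxynaphthalen-1-yl 4-methylbenzenesulfonate | Cc1ccc(S(=O)(=O)Oc2cccc3cccc(O)c23)cc1
F7 | step 2 | 5-bromo-8-hydroxynaphthalen-1-yl 4-methylbenzenesulfonate | Cc1ccc(S(=O)(=O)Oc2cccc3c(Br)ccc(O)c23)cc1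
F8 | step 2 | 5-bromo-8-(methoxymethoxy)naphthalen-1-yl 4-methylbenzenesulfonate | Cc1ccc(S(=O)(=O)Oc2cccc3c(Br)ccc(OCOC)c23)cc1
F9 | step 2 | 5-bromo-8-(methoxymethoxy)naphthalen-1-ol | COCOc1ccc(Br)c2cccc(O)c12
F10 | step 10 | 8-methoxynaphthalen-1-yl acetate | COc1cccc2cccc(OC(C)=O)c12
F11 | step 10 | 1-(1-hydroxy-8-methoxynaphthalen-2-yl)ethan-1-one | CC(=O)c1ccc2cccc(OC)c2c1O
A1 | alternative 1 | silylene-bridged trimer: diisopropylsilylene diether of the A1 and B1 oxygens with the A2–B2 bond closed (seven-membered dioxasilepine), unit C as MOM ether | COc1cccc2ccc3-c4cc(-c5ccc(OCOC)c6c(OC)cccc56)c5cccc(OC)c5c4O[Si](C(C)C)(C(C)C)Oc3c12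
A2 | alternative 1 | open diisopropylsilylene diether of 2-bromo-8-methoxynaphthalen-1-ol and 8-methoxy-4-[5-methoxy-4-(methoxymethoxy)naphthalen-1-yl]naphthalen-1-ol | COc1cccc2ccc(Br)c(O[Si](C(C)C)(C(C)C)Oc3ccc(-c4ccc(OCOC)c5c(OC)cccc45)c4cccc(OC)c34)c12
A3 | alternative 2 | 5-bromo-8-methoxy-2-{1-(benzyloxy)-4-[4-(benzyloxy)-5-methoxynaphthalen-1-yl]-8-methoxynaphthalen-2-yl}naphthalen-1-yl acetate | CC(=O)Oc1c(-c2cc(-c3ccc(OCc4ccccc4)c4c(OC)cccc34)c3cccc(OC)c3c2OCc2ccccc2)ccc2c(Br)ccc(OC)c12
A4 | alternative 2 | (E)-2-{1-(benzyloxy)-4-[4-(benzyloxy)-5-methoxynaphthalen-1-yl]-8-methoxynaphthalen-2-yl}-4-(2-bromo-5-methoxyphenyl)but-3-enoic acid, racemic | OC(=O)C(c1cc(-c2ccc(OCc3ccccc3)c3c(OC)cccc23)c2cccc(OC)c2c1OCc1ccccc1)/C=C/c1cc(OC)ccc1Br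
A5 | alternative 3 | 8-methoxy-2-{8-methoxy-1-(methoxymethoxy)-4-[5-methoxy-4-(methoxymethoxy)naphthalen-1-yl]naphthalen-2-yl}naphthalen-1-ol | COc1cccc2ccc(-c3cc(-c4ccc(OCOC)c5c(OC)cccc45)c4cccc(OC)c4c3OCOC)c(O)c12
A6 | alternative 3 | 8-methoxy-1H-isochromen-1-one (8-methoxyisocoumarin) | COc1cccc2ccoc(=O)c12
A7 | alternative 3 | ({8-methoxy-1-(methoxymethoxy)-4-[5-methoxy-4-(methoxymethoxy)naphthalen-1-yl]naphthalen-2-yl}methyl)magnesium bromide | Br[Mg]Cc1cc(-c2ccc(OCOC)c3c(OC)cccc23)c2cccc(OC)c2c1OCOC
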